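**Retrosynthetic overview** (flavanone numbering: O1, C2(Ph), C3, C4(=O), C4a, C5(OMe), C6, C7(=O), C8(prenyl)2, C8a; ring A = carbocycle, ring C = pyranone)
1. Griffinone A (20) is a cycloisomer of the open-chain hydroxy bis-ynone 16; one retro double conjugate addition opens both rings: O1–C8a (ring C) and C4a–C5 (ring A).
2. Enabling feature: the cross-conjugated array O1–C8a=C4a(–C4=O)–C5(OMe)=C6–C7=O. C8a and C5 are β-carbons of two enones at the alkyne oxidation level, held 1,3 by the non-enolisable quaternary C8.
3. Ring order in the forward sense: ring C first (alkoxide to C8a), then ring A (the C4a carbanion so created adds to C5).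
4. 16 comes from the C4–C4a bond (lithium acetylide 9 + aldehyde 7, then oxidation) and the C6–C7 bond (methoxyethynyllithium 12 + Weinreb amide 10).
5. 9 is made and used in one flask from keto amide 4 (gem-diprenylation of acetoacetic Weinreb amide 1 at C8, then methyl ketone to acetylide); 7 comes from ethyl (S)-3-hydroxy-3-phenylpropanoate 5, the only source of the C2 stereocentre.

Key step: step 8

Remark (assumption on the chemistry): methoxyethynyllithium 12 is assumed to form from acetal 11 and LiNEt2 as its ethoxy homologue does from the diethyl acetal; 1, 2, 5 and 11 are taken as commercial.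

**Step 1**
Reactants: 1 N-methoxy-N-methyl-3-oxobutanamide; 2 1-bromo-3-methylbut-2-ene (prenyl bromide)
Product: 4 2-acetyl-N-methoxy-N,5-dimethyl-2-(3-methylbut-2-en-1-yl)hex-4-enamide, via monoprenyl keto amide 3 (not isolated)
Conditions: NaH (2.2 equiv), 2 (2.3 equiv), THF/DMF, 0 °C → rt
Reagents that add atoms: 1-bromo-3-methylbut-2-ene (compound 2), CC(C)=CCBr
Why: Double C-alkylation of the 1,3-dicarbonyl sodium enolate (SN2 at the primary allylic bromide, twice) should install both prenyl groups on the carbon that becomes C8 and make it non-enolisable.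

**Step 2**
Reactants: 5 ethyl (3S)-3-hydroxy-3-phenylpropanoate
Product: 6 ethyl (3S)-3-phenyl-3-(triethylsilyloxy)propanoate
Conditions: Et3SiCl, imidazole, CH2Cl2, 0 °C → rt
Reagents that add atoms: chlorotriethylsilane, CC[Si](Cl)(CC)CC
Why: Standard silylation of a secondary alcohol; the triethylsilyl ether should survive the organolithium, hydride and MnO2 steps, is removable by mild fluoride, and the stereocentre is not touched.

**Step 3**
Reactants: 6 ethyl (3S)-3-phenyl-3-(triethylsilyloxy)propanoate
Product: 7 (3S)-3-phenyl-3-(triethylsilyloxy)propanal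
Conditions: i-Bu2AlH (1.1 equiv), CH2Cl2, −78 °C; aq KNaC4H4O6
Reagents that add atoms: none
Why: Partial reduction of an ester by i-Bu2AlH at −78 °C, where the aluminium hemiacetal persists until work-up, should give the aldehyde without touching the silyl ether or the stereocentre.

**Step 4**
Reactants: 4 2-acetyl-N-methoxy-N,5-dimethyl-2-(3-methylbut-2-en-1-yl)hex-4-enamide; 7 (3S)-3-phenyl-3-(triethylsilyloxy)propanal
Product: 10 (7S)-5-hydroxy-N-methoxy-N-methyl-2,2-bis(3-methylbut-2-en-1-yl)-7-phenyl-7-(triethylsilyloxy)hept-3-ynamide (both C5 epimers), via enol phosphate 8 (not isolated), via lithium acetylide 9 (not isolated)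
Conditions: 4 (1.25 equiv), LiN(i-Pr)2 (1.05 equiv per 4), THF, −78 °C; ClP(O)(OEt)2 (1.1 equiv), −78 °C → rt; LiN(i-Pr)2 (2.05 equiv), −78 → 0 °C; then 7 (1.0 equiv), −78 °C; aq NH4Cl
Reagents that add atoms: none
Why: One-flask conversion of a methyl ketone into a lithium acetylide by enol phosphate elimination, followed by 1,2-addition to an aldehyde: the kinetic lithium enolate of the methyl ketone (the only enolisable site) is O-phosphorylated, β-elimination with two equivalents of amide base should give the lithium acetylide directly (no allene can form next to the quaternary carbon), and the acetylide adds to 7 to form the C4–C4a bond, while the hindered tertiary Weinreb amide is inert at −78 °C, the amide base is matched to the enol phosphate and the acetylide is kept in excess so that no free amide base meets the enolisable aldehyde, and the new carbinol centre (mixture) is erased by the oxidation in step 6.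

**Step 5**
Reactants: 10 (7S)-5-hydroxy-N-methoxy-N-methyl-2,2-bis(3-methylbut-2-en-1-yl)-7-phenyl-7-(triethylsilyloxy)hept-3-ynamide; 11 2-chloro-1,1-dimethoxyethane
Product: 14 (9S)-7-hydroxy-1-methoxy-4,4-bis(3-methylbut-2-en-1-yl)-9-phenyl-9-(triethylsilyloxy)nona-1,5-diyn-3-one (both C7 epimers), via methoxyethynyllithium 12 (not isolated), via tetrahedral adduct 13 (not isolated)
Conditions: 11 (3 equiv), LiNEt2 (9 equiv), THF, 0 °C; then 10, −78 → 0 °C; inverse quench into cold aq NaH2PO4
Reagents that add atoms: 2-chloro-1,1-dimethoxyethane (compound 11), COC(CCl)OC, which reacts as methoxyethynyllithium 12, COC#C[Li]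
Why: Weinreb ketone synthesis: the alkoxyacetylide adds to the amide to give the chelated tetrahedral adduct (the free hydroxyl rides as its lithium alkoxide), and the alkoxy ynone should be released only on the mildly acidic quench, which also protonates the diethylamine before it can add to the ynone.

**Step 6**
Reactants: 14 (9S)-7-hydroxy-1-methoxy-4,4-bis(3-methylbut-2-en-1-yl)-9-phenyl-9-(triethylsilyloxy)nona-1,5-diyn-3-one
Product: 15 (9S)-1-methoxy-4,4-bis(3-methylbut-2-en-1-yl)-9-phenyl-9-(triethylsilyloxy)nona-1,5-diyne-3,7-dione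
Conditions: MnO2 (20 equiv), CH2Cl2, rt
Reagents that add atoms: none
Why: MnO2 oxidation of an activated propargylic alcohol under neutral heterogeneous conditions should give the ynone while sparing the acid-sensitive alkynyl ether, the silyl ether and the prenyl groups, and it removes the stereo-undefined carbinol centre.

**Step 7**
Reactants: 15 (9S)-1-methoxy-4,4-bis(3-methylbut-2-en-1-yl)-9-phenyl-9-(triethylsilyloxy)nona-1,5-diyne-3,7-dione
Product: 16 (9S)-9-hydroxy-1-methoxy-4,4-bis(3-methylbut-2-en-1-yl)-9-phenylnona-1,5-diyne-3,7-dione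
Conditions: Et3N·3HF, THF, 0 °C → rt; aq NaHCO3
Reagents that add atoms: none
Why: Fluoride cleavage of the secondary triethylsilyl ether with weakly acidic, non-basic Et3N·3HF should free the C2 hydroxyl without exposing the β-hydroxy ynone to base (retro-aldol, premature cyclisation) or to aqueous acid (hydration of the alkynyl ether).

**Step 8**
Reactants: 16 (9S)-9-hydroxy-1-methoxy-4,4-bis(3-methylbut-2-en-1-yl)-9-phenylnona-1,5-diyne-3,7-dione
Product: 20 griffinone A, via potassium alkoxide 17 (not isolated), via ring C vinyl carbanion 18 (not isolated), via bicyclic C6 carbanion 19 (not isolated)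
Conditions: KN(SiMe3)2 (0.1 equiv), THF (0.005 M), −78 → −40 °C; AcOH, −78 °C
Reagents that add atoms: none
Why: Proposed new method: the alkoxide 17, formed by the catalytic base, adds 6-endo-dig to C8a, the β-carbon of the C4 ynone, which closes ring C through the O1–C8a bond and, by the ring constraint, leaves the C4a carbanion 18 with its lone pair cis to C8; this carbanion adds 6-endo-dig to C5, the methoxy-bearing β-carbon of the second ynone, which closes ring A, and the C6 carbanion 19 is protonated by the next molecule of 16, whose alkoxide carries the chain, so that the whole step is a base-catalysed cycloisomerisation without by-product. The closest known reaction types are the base-mediated domino oxa-Michael/Michael and oxa-Michael/aldol reactions of ynones with ortho-hydroxyaryl enones and aldehydes, and the double conjugate addition to skipped diynones that gives 4-pyranones; here both acceptors are built into one chain and the second donor is a carbon. No new stereocentre arises: C2 is carried unchanged from 5, and substoichiometric base, low temperature and an acid quench are chosen so that the product is not opened at ring C by E1cB elimination from C3, the process that would scramble C2. The step needs chemoselectivity of the alkoxide for C8a over C5 (secured by ring size, six against ten members), regioselectivity for the β-carbons (secured by the polarisation of each ynone and, at C5, by the methoxy group), and C–C closure faster than C-protonation of 18 (favoured by the Thorpe–Ingold effect of the gem-diprenyl carbon C8 and by high dilution).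

**Compound list**
1 | N-methoxy-N-methyl-3-oxobutanamide | CC(=O)CC(=O)N(C)OC | starting material
2 | 1-bromo-3-methylbut-2-ene (prenyl bromide) | CC(C)=CCBr | starting material
3 | 2-acetyl-N-methoxy-N,5-dimethylhex-4-enamide (monoprenyl keto amide, racemic, not isolated) | CC(=O)C(CC=C(C)C)C(=O)N(C)OC | intermediate
4 | 2-acetyl-N-methoxy-N,5-dimethyl-2-(3-methylbut-2-en-1-yl)hex-4-enamide | CC(=O)C(CC=C(C)C)(CC=C(C)C)C(=O)N(C)OC | intermediate
5 | ethyl (3S)-3-hydroxy-3-phenylpropanoate | CCOC(=O)C[C@H](O)c1ccccc1 | starting material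
6 | ethyl (3S)-3-phenyl-3-(triethylsilyloxy)propanoate | CCOC(=O)C[C@H](O[Si](CC)(CC)CC)c1ccccc1 | intermediate
7 | (3S)-3-phenyl-3-(triethylsilyloxy)propanal | O=CC[C@H](O[Si](CC)(CC)CC)c1ccccc1 | intermediate
8 | diethyl 4-[methoxy(methyl)amino]-3,3-bis(3-methylbut-2-en-1-yl)-4-oxobut-1-en-2-yl phosphate (enol phosphate, not isolated) | C=C(OP(=O)(OCC)OCC)C(CC=C(C)C)(CC=C(C)C)C(=O)N(C)OC | intermediate
9 | lithium acetylide, the lithium salt of 2-ethynyl-N-methoxy-N,5-dimethyl-2-(3-methylbut-2-en-1-yl)hex-4-enamide (not isolated) | [Li]C#CC(CC=C(C)C)(CC=C(C)C)C(=O)N(C)OC | intermediate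
10 | (7S)-5-hydroxy-N-methoxy-N-methyl-2,2-bis(3-methylbut-2-en-1-yl)-7-phenyl-7-(triethylsilyloxy)hept-3-ynamide (both C5 epimers) | CON(C)C(=O)C(CC=C(C)C)(CC=C(C)C)C#CC(O)C[C@H](O[Si](CC)(CC)CC)c1ccccc1 | intermediate
11 | 2-chloro-1,1-dimethoxyethane | COC(CCl)OC | starting material
12 | methoxyethynyllithium (not isolated) | COC#C[Li] | intermediate
13 | dilithium tetrahedral adduct of 10 and 12 (not isolated) | COC#CC(O[Li])(N(C)OC)C(CC=C(C)C)(CC=C(C)C)C#CC(O[Li])C[C@H](O[Si](CC)(CC)CC)c1ccccc1 | intermediate
14 | (9S)-7-hydroxy-1-methoxy-4,4-bis(3-methylbut-2-en-1-yl)-9-phenyl-9-(triethylsilyloxy)nona-1,5-diyn-3-one (both C7 epimers) | COC#CC(=O)C(CC=C(C)C)(CC=C(C)C)C#CC(O)C[C@H](O[Si](CC)(CC)CC)c1ccccc1 | intermediate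
15 | (9S)-1-methoxy-4,4-bis(3-methylbut-2-en-1-yl)-9-phenyl-9-(triethylsilyloxy)nona-1,5-diyne-3,7-dione | COC#CC(=O)C(CC=C(C)C)(CC=C(C)C)C#CC(=O)C[C@H](O[Si](CC)(CC)CC)c1ccccc1 | intermediate
16 | (9S)-9-hydroxy-1-methoxy-4,4-bis(3-methylbut-2-en-1-yl)-9-phenylnona-1,5-diyne-3,7-dione | COC#CC(=O)C(CC=C(C)C)(CC=C(C)C)C#CC(=O)C[C@H](O)c1ccccc1 | intermediate
17 | potassium alkoxide of 16 (not isolated) | COC#CC(=O)C(CC=C(C)C)(CC=C(C)C)C#CC(=O)C[C@H]([O-])c1ccccc1.[K+] | intermediate
18 | ring C vinyl carbanion (potassium salt, carbanion at C4a, not isolated) | COC#CC(=O)C(CC=C(C)C)(CC=C(C)C)C1=[C-]C(=O)C[C@@H](c2ccccc2)O1.[K+] | intermediate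
19 | bicyclic C6 carbanion (potassium salt, not isolated) | COC1=[C-]C(=O)C(CC=C(C)C)(CC=C(C)C)C2=C1C(=O)C[C@@H](c1ccccc1)O2.[K+] | intermediate
20 | griffinone A, (2S)-5-methoxy-8,8-bis(3-methylbut-2-en-1-yl)-2-phenyl-2,3-dihydro-4H-chromene-4,7(8H)-dione | COC1=CC(=O)C(CC=C(C)C)(CC=C(C)C)C2=C1C(=O)C[C@@H](c1ccccc1)O2 | target

**Totals**
Total step count: 8. Longest linear sequence: 7 steps (steps 2, 3, 4, 5, 6, 7, 8 from 5); the branch from 1 has 6 steps (steps 1, 4, 5, 6, 7, 8).

**Steps most likely to fail**

Step 8 (proposed new method). The C4a carbanion may be protonated before it closes ring A, which strands the material as the monocyclic dihydropyranone. Base may also open ring C of the product by elimination from C3 and so erode the C2 configuration. The fallback uses known reactions and builds ring A first with a stabilised enolate, then ring C by acid; it sets out from 4 and 7 and comes back at 20. The kinetic lithium enolate of methyl ketone 4 (LiN(i-Pr)2, THF, −78 °C) would be added to aldehyde 7 to give the β-hydroxy ketone F1 (aldol addition). Dess–Martin oxidation would give the β-diketone F2. Excess methoxyethynyllithium 12, whose first equivalent masks the diketone as its enolate, would convert the Weinreb amide into the alkoxy ynone F3. Et3N in CH2Cl2 should then bring about the intramolecular Michael addition of the 1,3-diketone carbon C4a to C5 (6-endo-dig, C-alkylation under thermodynamic control) to give the monocyclic enol F4 with the methoxy group fixed at C5. Et3N·3HF would remove the silyl group to give the hydroxy triketone F5. Catalytic TsOH in CH2Cl2 over molecular sieves should effect the cyclodehydration of the δ-hydroxy-β-diketone unit: the C2 hydroxyl adds to the C8a carbonyl with loss of water, so O1–C8a is again the ring-closing bond and C2 keeps its configuration, giving 20. A regioisomer from attack at C5 would have to be separated.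

Step 5. Addition to the neopentyl-type Weinreb amide may be slow, the amide base may cleave the N–O bond, and liberated diethylamine may add to the alkoxy ynone during work-up. The fallback changes from acylation to aldehyde addition and oxidation; it sets out from 10 and comes back at 15. i-Bu2AlH (2.2 equiv, THF, −78 °C) would reduce the Weinreb amide of 10 to the aldehyde F6. Methoxyethynyllithium 12 would add to this more reactive electrophile to give the bis-propargylic diol F7, a stable carbinol that is not affected by amine on work-up. MnO2 would then oxidise both carbinols in one operation to 15.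

Step 7. Fluoride or HF may add across the push–pull alkynyl ether, or the freed hydroxy ynone may cyclise prematurely with C-protonation. The fallback avoids the protecting group altogether; it sets out from 5 and 4 and comes back at 16. Direct amidation of 5 (MeNHOMe·HCl, i-PrMgCl, THF, −20 °C) would give the hydroxy Weinreb amide F8. Its magnesium alkoxide would be treated with lithium acetylide 9, generated from 4 exactly as in step 4, to give the tetrahedral adduct F9, in which the future C4 ketone stays masked as the metal hemiaminal. Without work-up, 12 would be added to convert the second, hindered Weinreb amide into the bis-adduct F10. A single inverse quench into cold aq NaH2PO4 should release both ketones and the free hydroxyl as 16.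

**Further compounds**
F1 | step 8 | (7S)-5-hydroxy-N-methoxy-N-methyl-2,2-bis(3-methylbut-2-en-1-yl)-3-oxo-7-phenyl-7-(triethylsilyloxy)heptanamide (both C5 epimers) | CON(C)C(=O)C(CC=C(C)C)(CC=C(C)C)C(=O)CC(O)C[C@H](O[Si](CC)(CC)CC)c1ccccc1
F2 | step 8 | (7S)-N-methoxy-N-methyl-2,2-bis(3-methylbut-2-en-1-yl)-3,5-dioxo-7-phenyl-7-(triethylsilyloxy)heptanamide | CON(C)C(=O)C(CC=C(C)C)(CC=C(C)C)C(=O)CC(=O)C[C@H](O[Si](CC)(CC)CC)c1ccccc1
F3 | step 8 | (9S)-1-methoxy-4,4-bis(3-methylbut-2-en-1-yl)-9-phenyl-9-(triethylsilyloxy)non-1-yne-3,5,7-trione | COC#CC(=O)C(CC=C(C)C)(CC=C(C)C)C(=O)CC(=O)C[C@H](O[Si](CC)(CC)CC)c1ccccc1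
F4 | step 8 | 5-hydroxy-3-methoxy-6,6-bis(3-methylbut-2-en-1-yl)-4-[(3S)-3-phenyl-3-(triethylsilyloxy)propanoyl]cyclohexa-2,4-dien-1-one | COC1=CC(=O)C(CC=C(C)C)(CC=C(C)C)C(O)=C1C(=O)C[C@H](O[Si](CC)(CC)CC)c1ccccc1
F5 | step 8 | 5-hydroxy-4-[(3S)-3-hydroxy-3-phenylpropanoyl]-3-methoxy-6,6-bis(3-methylbut-2-en-1-yl)cyclohexa-2,4-dien-1-one | COC1=CC(=O)C(CC=C(C)C)(CC=C(C)C)C(O)=C1C(=O)C[C@H](O)c1ccccc1
F6 | step 5 | (7S)-5-hydroxy-2,2-bis(3-methylbut-2-en-1-yl)-7-phenyl-7-(triethylsilyloxy)hept-3-ynal (both C5 epimers) | O=CC(CC=C(C)C)(CC=C(C)C)C#CC(O)C[C@H](O[Si](CC)(CC)CC)c1ccccc1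
F7 | step 5 | (9S)-1-methoxy-4,4-bis(3-methylbut-2-en-1-yl)-9-phenyl-9-(triethylsilyloxy)nona-1,5-diyne-3,7-diol (mixture of epimers) | COC#CC(O)C(CC=C(C)C)(CC=C(C)C)C#CC(O)C[C@H](O[Si](CC)(CC)CC)c1ccccc1
F8 | step 7 | (3S)-3-hydroxy-N-methoxy-N-methyl-3-phenylpropanamide | CON(C)C(=O)C[C@H](O)c1ccccc1
F9 | step 7 | tetrahedral adduct of F8 and 9 (metal alkoxide, drawn in the protonated form) | CON(C)C(O)(C[C@H](O)c1ccccc1)C#CC(CC=C(C)C)(CC=C(C)C)C(=O)N(C)OC
F10 | step 7 | bis-adduct of F9 and 12 (metal alkoxide, drawn in the protonated form) | CON(C)C(O)(C[C@H](O)c1ccccc1)C#CC(CC=C(C)C)(CC=C(C)C)C(O)(N(C)OC)C#COC
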